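**Retrosynthetic overview**
- The cage is opened in turn at C1–benzoyl (bridgehead acylation), C1–C2 (intramolecular aldol then oxidation, closing trione ring A last), C5–geranyl (β-diketone alkylation) and C5–C4 (intramolecular aldol then oxidation, closing the seven-membered ring).
- Cyclohexanone ring B comes from a cyclopentane-bearing propanal and methyl vinyl ketone: an amine-catalysed intermolecular Michael addition is the key fragment union and sets C7; aldol condensation and two methyl cuprate additions finish ring B with its gem-dimethyl C8.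
- The cyclopentane comes from an alkylidene malonate and a thioacetate silyl ketene acetal by a copper bis(oxazoline)-catalysed intermolecular Mukaiyama–Michael addition (sets C11), malonate ring closure, Krapcho reaction and trans-selective enolate alkoxymethylation (sets C3).
- Ring order: cyclopentane, then cyclohexanone ring B, then the seven-membered ring, then trione ring A, which completes the homoadamantane cage.

Locants used in the explanations (target numbering): C1 benzoyl bridgehead; C2, C4, C9 carbonyls; C3 quaternary carbon shared with the cyclopentane; C5 geranyl bridgehead; C6 CH2; C7 CH; C8 CMe2; C10 (CH2) and C11 (CH) the two-carbon bridge; C12 CMe2, C13 and C14 the cyclopentane CH2 groups (C14 on C3). Locants inside systematic names are the usual ones. "Cp" = (1R,2S)-2-(benzyloxymethyl)-2-(tert-butyldiphenylsilyloxymethyl)-5,5-dimethylcyclopentyl.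

Assumption: in step 5 the (R,R)-ligand is taken to give the (S)-adduct; if the observed sense is opposite, the (S,S)-ligand is used and nothing else changes.

**Step 1**
Reactants: 1 methyl isobutyrate; 2 1-bromo-2-chloroethane
Product: 3 methyl 4-chloro-2,2-dimethylbutanoate
Conditions: LiN(i-Pr)2, THF, −78 °C → rt
Reagents that add atoms: none
Why: Ester enolate alkylation (SN2 at the C–Br end) builds the future C12 quaternary carbon with its C13–C14 chloroethyl arm.

**Step 2**
Reactants: 3 methyl 4-chloro-2,2-dimethylbutanoate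
Product: 4 4-chloro-2,2-dimethylbutanal
Conditions: i-Bu2AlH (1.05 equiv), CH2Cl2, −78 °C
Reagents that add atoms: none
Why: Partial ester reduction works because the hindered aluminium hemiacetal is stable at −78 °C and releases the aldehyde only on work-up.

**Step 3**
Reactants: 4 4-chloro-2,2-dimethylbutanal; 5 dimethyl malonate
Product: 6 dimethyl 2-(4-chloro-2,2-dimethylbutylidene)malonate
Conditions: TiCl4, pyridine, THF, 0 °C → rt
Reagents that add atoms: none
Why: The Lehnert variant of the Knoevenagel condensation tolerates α-quaternary aldehydes and gives the chelating Michael acceptor.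

**Step 4**
Reactants: 7 S-tert-butyl ethanethioate
Product: 8 1-(tert-butylsulfanyl)-1-(trimethylsilyloxy)ethene
Conditions: LiN(i-Pr)2, THF, −78 °C; Me3SiCl
Reagents that add atoms: chlorotrimethylsilane, C[Si](C)(C)Cl
Why: O-silylation of the thioester enolate gives the silyl ketene thioacetal nucleophile for the Mukaiyama–Michael reaction.

**Step 5**
Reactants: 6 dimethyl 2-(4-chloro-2,2-dimethylbutylidene)malonate; 8 1-(tert-butylsulfanyl)-1-(trimethylsilyloxy)ethene
Product: 9 dimethyl 2-[(3S)-1-(tert-butylsulfanyl)-6-chloro-4,4-dimethyl-1-oxohexan-3-yl]malonate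
Conditions: Cu(SbF6)2 / (R,R)-2,2'-(propane-2,2-diyl)bis(4-tert-butyl-4,5-dihydrooxazole) (10 mol %), (CF3)2CHOH (2 equiv), PhMe/CH2Cl2 3:1, −78 °C
Reagents that add atoms: none
Why: In this intermolecular Mukaiyama–Michael addition the malonate chelates the chiral divalent copper Lewis acid, the ketene acetal adds to the exposed face of the alkylidene carbon and sets C11 as S, and the fluorinated alcohol turns the catalyst over by silyl transfer.

**Step 6**
Reactants: 9 dimethyl 2-[(3S)-1-(tert-butylsulfanyl)-6-chloro-4,4-dimethyl-1-oxohexan-3-yl]malonate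
Product: 10 dimethyl (2R)-2-[2-(tert-butylsulfanyl)-2-oxoethyl]-3,3-dimethylcyclopentane-1,1-dicarboxylate
Conditions: Cs2CO3, NaI (cat.), DMF, 50 °C
Reagents that add atoms: none
Why: Intramolecular malonate alkylation (5-exo-tet, helped by the gem-dimethyl group) closes the cyclopentane and makes C3 quaternary without touching the non-acidic C11 centre.

**Step 7**
Reactants: 10 dimethyl (2R)-2-[2-(tert-butylsulfanyl)-2-oxoethyl]-3,3-dimethylcyclopentane-1,1-dicarboxylate
Product: 11 dimethyl (2R)-3,3-dimethyl-2-(2-oxoethyl)cyclopentane-1,1-dicarboxylate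
Conditions: i-Bu2AlH (1.1 equiv), PhMe, −78 °C
Reagents that add atoms: none
Why: The thioester is much more electrophilic than the two neopentyl-type methyl esters, so one equivalent of hydride at low temperature reduces it selectively to the aldehyde.

**Step 8**
Reactants: 11 dimethyl (2R)-3,3-dimethyl-2-(2-oxoethyl)cyclopentane-1,1-dicarboxylate
Product: 12 dimethyl (2R)-2-(3-methoxyprop-2-enyl)-3,3-dimethylcyclopentane-1,1-dicarboxylate (E/Z mixture)
Conditions: Ph3P(CH2OMe)Cl, KN(SiMe3)2, THF, 0 °C; then 11, −78 °C → rt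
Reagents that add atoms: (methoxymethyl)triphenylphosphonium chloride, COC[P+](c1ccccc1)(c1ccccc1)c1ccccc1.[Cl-]
Why: Wittig methoxymethylenation adds C8 as a masked aldehyde that survives the basic and reducing steps that follow.

**Step 9**
Reactants: 12 dimethyl (2R)-2-(3-methoxyprop-2-enyl)-3,3-dimethylcyclopentane-1,1-dicarboxylate
Product: 13 methyl (2S)-2-(3-methoxyprop-2-enyl)-3,3-dimethylcyclopentane-1-carboxylate (C1 epimers)
Conditions: LiCl, H2O, DMSO, 160 °C
Reagents that add atoms: none
Why: Krapcho dealkoxycarbonylation leaves one ester on C3, whose configuration does not matter because it is re-enolised in the next step.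

**Step 10**
Reactants: 13 methyl (2S)-2-(3-methoxyprop-2-enyl)-3,3-dimethylcyclopentane-1-carboxylate
Product: 14 methyl (1S,2R)-1-(benzyloxymethyl)-2-(3-methoxyprop-2-enyl)-3,3-dimethylcyclopentane-1-carboxylate
Conditions: LiN(i-Pr)2, THF, −78 °C; BnOCH2Cl, −78 → −20 °C
Reagents that add atoms: benzyl chloromethyl ether, ClCOCc1ccccc1
Why: Alkylation of the exocyclic ester enolate occurs anti to the adjacent C11 side chain, so the CH2OBn group (future C4) ends up trans and the ester (future C2) cis to C10, which sets C3.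

**Step 11**
Reactants: 14 methyl (1S,2R)-1-(benzyloxymethyl)-2-(3-methoxyprop-2-enyl)-3,3-dimethylcyclopentane-1-carboxylate
Product: 15 [(1R,2R)-1-(benzyloxymethyl)-2-(3-methoxyprop-2-enyl)-3,3-dimethylcyclopentyl]methanol
Conditions: LiAlH4, THF, 0 °C
Reagents that add atoms: none
Why: Hydride reduction converts the remaining ester into the neopentyl alcohol that will become C2.

**Step 12**
Reactants: 15 [(1R,2R)-1-(benzyloxymethyl)-2-(3-methoxyprop-2-enyl)-3,3-dimethylcyclopentyl]methanol
Product: 16 {[(1S,2R)-1-(benzyloxymethyl)-2-(3-methoxyprop-2-enyl)-3,3-dimethylcyclopentyl]methoxy}(tert-butyl)diphenylsilane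
Conditions: t-BuPh2SiCl, imidazole, DMAP (cat.), DMF, 40 °C
Reagents that add atoms: tert-butyl(chloro)diphenylsilane, CC(C)(C)[Si](Cl)(c1ccccc1)c1ccccc1
Why: Silylation gives an acid-stable ether that is orthogonal to the benzyl ether, so the C4 and C2 arms can be unmasked one at a time.

**Step 13**
Reactants: 16 {[(1S,2R)-1-(benzyloxymethyl)-2-(3-methoxyprop-2-enyl)-3,3-dimethylcyclopentyl]methoxy}(tert-butyl)diphenylsilane
Product: 17 3-Cp-propanal
Conditions: 1 M HCl, THF, rt
Reagents that add atoms: water, O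
Why: Mild acid hydrolysis of the enol ether unmasks the aldehyde whose α-carbon is C7.

**Step 14**
Reactants: 17 3-Cp-propanal; 18 methyl vinyl ketone
Product: 19 (2S)-2-(Cp-methyl)-5-oxohexanal
Conditions: (S)-2-[methoxy(diphenyl)methyl]pyrrolidine (10 mol %), ethyl 3,4-dihydroxybenzoate (20 mol %), neat, 4 °C
Reagents that add atoms: none
Why: In this intermolecular enamine Michael addition the E-enamine is shielded on the face syn to the diphenylmethyl group, so the enone adds to the opposite face and sets C7 as S under catalyst control, independent of the remote C11 centre.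

**Step 15**
Reactants: 19 (2S)-2-(Cp-methyl)-5-oxohexanal
Product: 20 (4S)-4-(Cp-methyl)cyclohex-2-en-1-one
Conditions: LiOH (0.2 equiv), i-PrOH, rt
Reagents that add atoms: none
Why: Intramolecular aldol condensation of the methyl ketone onto the aldehyde (Robinson-type closure) forms ring B and leaves the γ-stereocentre C7 untouched.

**Step 16**
Reactants: 20 (4S)-4-(Cp-methyl)cyclohex-2-en-1-one
Product: 21 {[(3S,4S)-3-methyl-4-(Cp-methyl)cyclohex-1-en-1-yl]oxy}trimethylsilane
Conditions: MeLi (2 equiv), CuI (1 equiv), Et2O, 0 °C; then 20, Me3SiCl, −78 °C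
Reagents that add atoms: lithium dimethylcuprate, [Li+].C[Cu-]C; chlorotrimethylsilane, C[Si](C)(C)Cl
Why: Gilman conjugate addition occurs anti to the C7 substituent (a temporary trans centre at C8), and trapping the enolate as its silyl ether fixes the regiochemistry for dehydrogenation.

**Step 17**
Reactants: 21 {[(3S,4S)-3-methyl-4-(Cp-methyl)cyclohex-1-en-1-yl]oxy}trimethylsilane
Product: 22 (4S)-3-methyl-4-(Cp-methyl)cyclohex-2-en-1-one
Conditions: Pd(OAc)2 (1.05 equiv), MeCN, rt
Reagents that add atoms: none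
Why: Saegusa–Ito oxidation (divalent palladium enolate, then β-hydride elimination) regenerates the enone, now with a methyl group on C8.

**Step 18**
Reactants: 22 (4S)-3-methyl-4-(Cp-methyl)cyclohex-2-en-1-one
Product: 24 (4S)-4-(Cp-methyl)-3,3-dimethylcyclohexan-1-one, via trimethylsilyl enol ether 23 (not isolated)
Conditions: MeLi (2 equiv), CuI (1 equiv), Et2O, 0 °C; then 22, Me3SiCl, −78 → −20 °C; 1 M HCl work-up
Reagents that add atoms: lithium dimethylcuprate, [Li+].C[Cu-]C
Why: A second silyl-accelerated cuprate conjugate addition creates the C8 gem-dimethyl group, and acidic work-up hydrolyses the silyl enol ether to the ring B ketone.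

**Step 19**
Reactants: 24 (4S)-4-(Cp-methyl)-3,3-dimethylcyclohexan-1-one
Product: 25 (4S)-4-{[(1R,2S)-2-(hydroxymethyl)-2-(tert-butyldiphenylsilyloxymethyl)-5,5-dimethylcyclopentyl]methyl}-3,3-dimethylcyclohexan-1-one
Conditions: H2 (1 atm), Pd/C (10 wt % Pd on carbon), EtOAc, rt
Reagents that add atoms: none
Why: Hydrogenolysis removes the benzyl ether (trans arm, future C4) while ketone and silyl ether are inert and no alkene is yet present.

**Step 20**
Reactants: 25 (4S)-4-{[(1R,2S)-2-(hydroxymethyl)-2-(tert-butyldiphenylsilyloxymethyl)-5,5-dimethylcyclopentyl]methyl}-3,3-dimethylcyclohexan-1-one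
Product: 26 (1R,2R)-1-(tert-butyldiphenylsilyloxymethyl)-2-{[(1S)-2,2-dimethyl-4-oxocyclohexyl]methyl}-3,3-dimethylcyclopentane-1-carbaldehyde
Conditions: Dess–Martin periodinane, CH2Cl2, rt
Reagents that add atoms: none
Why: Dess–Martin oxidation gives the non-enolisable neopentyl aldehyde (C4) that serves as the acceptor for the first ring closure.

**Step 21**
Reactants: 26 (1R,2R)-1-(tert-butyldiphenylsilyloxymethyl)-2-{[(1S)-2,2-dimethyl-4-oxocyclohexyl]methyl}-3,3-dimethylcyclopentane-1-carbaldehyde
Product: 27 tricyclic C4-hydroxy ketone with the C5–C4 bond formed (carbinol epimers)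
Conditions: LiN(SiMe3)2 (1.1 equiv), THF (0.01 M), −78 °C; AcOH
Reagents that add atoms: none
Why: Enolisation at the unhindered C5 methylene (C1 is neopentyl) is followed by a seven-membered intramolecular aldol addition, and because the four-atom tether can only bridge ring B cis-1,3 the C5 configuration follows from C7, while the carbinol centre is removed in the next step.

**Step 22**
Reactants: 27 tricyclic C4-hydroxy ketone
Product: 28 tricyclic C4,C9-diketone with C5–H
Conditions: Dess–Martin periodinane, CH2Cl2, rt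
Reagents that add atoms: none
Why: Oxidation of the β-hydroxy ketone gives the β-diketone that makes C5 the only acidic carbon.

**Step 23**
Reactants: 28 tricyclic C4,C9-diketone with C5–H; 29 geranyl bromide
Product: 30 C5-geranyl tricyclic diketone
Conditions: NaH (1.05 equiv), THF, 0 °C; then 29, rt
Reagents that add atoms: none
Why: C-alkylation of the β-diketone enolate (SN2, E-alkene retained) places geranyl in the only available outward position at C5, so the quaternary C5 configuration is fixed by the ring system.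

**Step 24**
Reactants: 30 C5-geranyl tricyclic diketone
Product: 31 C5-geranyl tricyclic diketone with free CH2OH on C3
Conditions: HF·pyridine, pyridine, THF, 0 °C → rt
Reagents that add atoms: none
Why: Acidic fluoride desilylation frees the cis hydroxymethyl arm without generating an alkoxide that could trigger retro-Claisen cleavage of the non-enolisable diketone.

**Step 25**
Reactants: 31 C5-geranyl tricyclic diketone with free CH2OH on C3
Product: 32 C5-geranyl tricyclic diketone with CHO (C2) on C3
Conditions: Dess–Martin periodinane, CH2Cl2, rt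
Reagents that add atoms: none
Why: Dess–Martin oxidation gives the C2 aldehyde, which the cis relationship to C10 holds next to C1.

**Step 26**
Reactants: 32 C5-geranyl tricyclic diketone with CHO (C2) on C3
Product: 33 caged C2-hydroxy diketone with the C1–C2 bond formed (carbinol epimers)
Conditions: LiN(SiMe3)2 (1.1 equiv), THF, −78 → −40 °C; AcOH
Reagents that add atoms: none
Why: C1 is now the only enolisable position, so a six-membered intramolecular aldol addition closes ring A and the homoadamantane cage, with the C1 configuration dictated by the cage.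

**Step 27**
Reactants: 33 caged C2-hydroxy diketone
Product: 34 caged 2,4,9-trione with C1–H (1-debenzoyl target)
Conditions: Dess–Martin periodinane, CH2Cl2, rt
Reagents that add atoms: none
Why: Oxidation removes the carbinol centre and completes the non-enolisable trione, leaving C1–H as the only α-hydrogen.

**Step 28**
Reactants: 34 caged 2,4,9-trione with C1–H; 35 benzoyl chloride
Product: 36 CNP0168637.1
Conditions: lithium 2,2,6,6-tetramethylpiperidide (LiTMP, 1.3 equiv), THF, −78 °C; then 35, −78 °C
Reagents that add atoms: none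
Why: Bridgehead deprotonation between C2=O and C9=O gives a configurationally locked carbanion that is C-acylated with retention (it cannot O-acylate as a planar enolate), installing the benzoyl group on quaternary C1.

**Compound list**
1 | methyl isobutyrate | COC(=O)C(C)C | starting material
2 | 1-bromo-2-chloroethane | ClCCBr | starting material
3 | methyl 4-chloro-2,2-dimethylbutanoate | COC(=O)C(C)(C)CCCl | intermediate
4 | 4-chloro-2,2-dimethylbutanal | O=CC(C)(C)CCCl | intermediate
5 | dimethyl malonate | COC(=O)CC(=O)OC | starting material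
6 | dimethyl 2-(4-chloro-2,2-dimethylbutylidene)malonate | COC(=O)C(=CC(C)(C)CCCl)C(=O)OC | intermediate
7 | S-tert-butyl ethanethioate | CC(=O)SC(C)(C)C | starting material
8 | 1-(tert-butylsulfanyl)-1-(trimethylsilyloxy)ethene | C=C(O[Si](C)(C)C)SC(C)(C)C | intermediate
9 | dimethyl 2-[(3S)-1-(tert-butylsulfanyl)-6-chloro-4,4-dimethyl-1-oxohexan-3-yl]malonate | COC(=O)C(C(=O)OC)[C@H](CC(=O)SC(C)(C)C)C(C)(C)CCCl | intermediate
10 | dimethyl (2R)-2-[2-(tert-butylsulfanyl)-2-oxoethyl]-3,3-dimethylcyclopentane-1,1-dicarboxylate | COC(=O)C1(C(=O)OC)CCC(C)(C)[C@H]1CC(=O)SC(C)(C)C | intermediate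
11 | dimethyl (2R)-3,3-dimethyl-2-(2-oxoethyl)cyclopentane-1,1-dicarboxylate | COC(=O)C1(C(=O)OC)CCC(C)(C)[C@H]1CC=O | intermediate
12 | dimethyl (2R)-2-(3-methoxyprop-2-enyl)-3,3-dimethylcyclopentane-1,1-dicarboxylate (E/Z mixture) | COC(=O)C1(C(=O)OC)CCC(C)(C)[C@H]1CC=COC | intermediate
13 | methyl (2S)-2-(3-methoxyprop-2-enyl)-3,3-dimethylcyclopentane-1-carboxylate (C1 epimers, E/Z mixture) | COC(=O)C1CCC(C)(C)[C@H]1CC=COC | intermediate
14 | methyl (1S,2R)-1-(benzyloxymethyl)-2-(3-methoxyprop-2-enyl)-3,3-dimethylcyclopentane-1-carboxylate (E/Z mixture) | COC(=O)[C@@]1(COCc2ccccc2)CCC(C)(C)[C@H]1CC=COC | intermediate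
15 | [(1R,2R)-1-(benzyloxymethyl)-2-(3-methoxyprop-2-enyl)-3,3-dimethylcyclopentyl]methanol (E/Z mixture) | OC[C@@]1(COCc2ccccc2)CCC(C)(C)[C@H]1CC=COC | intermediate
16 | {[(1S,2R)-1-(benzyloxymethyl)-2-(3-methoxyprop-2-enyl)-3,3-dimethylcyclopentyl]methoxy}(tert-butyl)diphenylsilane (E/Z mixture) | CC(C)(C)[Si](c1ccccc1)(c1ccccc1)OC[C@@]1(COCc2ccccc2)CCC(C)(C)[C@H]1CC=COC | intermediate
17 | 3-[(1R,2S)-2-(benzyloxymethyl)-2-(tert-butyldiphenylsilyloxymethyl)-5,5-dimethylcyclopentyl]propanal | CC(C)(C)[Si](c1ccccc1)(c1ccccc1)OC[C@@]1(COCc2ccccc2)CCC(C)(C)[C@H]1CCC=O | intermediate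
18 | methyl vinyl ketone (but-3-en-2-one) | CC(=O)C=C | starting material
19 | (2S)-2-{[(1R,2S)-2-(benzyloxymethyl)-2-(tert-butyldiphenylsilyloxymethyl)-5,5-dimethylcyclopentyl]methyl}-5-oxohexanal | O=C[C@@H](CCC(C)=O)C[C@@H]1C(C)(C)CC[C@]1(COCc2ccccc2)CO[Si](c2ccccc2)(c2ccccc2)C(C)(C)C | intermediate
20 | (4S)-4-{[(1R,2S)-2-(benzyloxymethyl)-2-(tert-butyldiphenylsilyloxymethyl)-5,5-dimethylcyclopentyl]methyl}cyclohex-2-en-1-one | O=C1C=C[C@H](C[C@@H]2C(C)(C)CC[C@]2(COCc3ccccc3)CO[Si](c3ccccc3)(c3ccccc3)C(C)(C)C)CC1 | intermediate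
21 | {[(3S,4S)-4-{[(1R,2S)-2-(benzyloxymethyl)-2-(tert-butyldiphenylsilyloxymethyl)-5,5-dimethylcyclopentyl]methyl}-3-methylcyclohex-1-en-1-yl]oxy}trimethylsilane | C[Si](C)(C)OC1=C[C@@H](C)[C@H](C[C@@H]2C(C)(C)CC[C@]2(COCc3ccccc3)CO[Si](c3ccccc3)(c3ccccc3)C(C)(C)C)CC1 | intermediate
22 | (4S)-4-{[(1R,2S)-2-(benzyloxymethyl)-2-(tert-butyldiphenylsilyloxymethyl)-5,5-dimethylcyclopentyl]methyl}-3-methylcyclohex-2-en-1-one | O=C1C=C(C)[C@H](C[C@@H]2C(C)(C)CC[C@]2(COCc3ccccc3)CO[Si](c3ccccc3)(c3ccccc3)C(C)(C)C)CC1 | intermediate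
23 | {[(4S)-4-{[(1R,2S)-2-(benzyloxymethyl)-2-(tert-butyldiphenylsilyloxymethyl)-5,5-dimethylcyclopentyl]methyl}-3,3-dimethylcyclohex-1-en-1-yl]oxy}trimethylsilane | C[Si](C)(C)OC1=CC(C)(C)[C@H](C[C@@H]2C(C)(C)CC[C@]2(COCc3ccccc3)CO[Si](c3ccccc3)(c3ccccc3)C(C)(C)C)CC1 | intermediate
24 | (4S)-4-{[(1R,2S)-2-(benzyloxymethyl)-2-(tert-butyldiphenylsilyloxymethyl)-5,5-dimethylcyclopentyl]methyl}-3,3-dimethylcyclohexan-1-one | O=C1CC(C)(C)[C@H](C[C@@H]2C(C)(C)CC[C@]2(COCc3ccccc3)CO[Si](c3ccccc3)(c3ccccc3)C(C)(C)C)CC1 | intermediate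
25 | (4S)-4-{[(1R,2S)-2-(hydroxymethyl)-2-(tert-butyldiphenylsilyloxymethyl)-5,5-dimethylcyclopentyl]methyl}-3,3-dimethylcyclohexan-1-one | O=C1CC(C)(C)[C@H](C[C@@H]2C(C)(C)CC[C@]2(CO)CO[Si](c3ccccc3)(c3ccccc3)C(C)(C)C)CC1 | intermediate
26 | (1R,2R)-1-(tert-butyldiphenylsilyloxymethyl)-2-{[(1S)-2,2-dimethyl-4-oxocyclohexyl]methyl}-3,3-dimethylcyclopentane-1-carbaldehyde | O=C1CC(C)(C)[C@H](C[C@@H]2C(C)(C)CC[C@]2(C=O)CO[Si](c3ccccc3)(c3ccccc3)C(C)(C)C)CC1 | intermediate
27 | tricyclic aldol (tricyclo[7.3.1.0(3,7)]tridecane skeleton): ring B (C5, C6, C7, C8 gem-dimethyl, C1H2, C9=O) bridged from C5 to C7 by C4H(OH)–C3–C11H–C10H2; C3 bears CH2OSi(t-Bu)Ph2 cis to C10 and closes the 12,12-dimethylcyclopentane; C5–C4 and C7–C10 bonds cis on ring B, C4 trans to C10 on the cyclopentane, C11 R, C4 carbinol epimers | O=C1CC(C)(C)[C@H]2C[C@@H]1C(O)[C@]1(CO[Si](c3ccccc3)(c3ccccc3)C(C)(C)C)CCC(C)(C)[C@H]1C2 | intermediate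
28 | tricyclic β-diketone: as 27 with C4=O (C5–H between C4=O and C9=O) | O=C1CC(C)(C)[C@H]2C[C@@H]1C(=O)[C@]1(CO[Si](c3ccccc3)(c3ccccc3)C(C)(C)C)CCC(C)(C)[C@H]1C2 | intermediate
29 | geranyl bromide, (2E)-1-bromo-3,7-dimethylocta-2,6-diene | CC(C)=CCC/C(C)=C/CBr | starting material
30 | as 28 with (E)-geranyl on quaternary C5 (outward bridgehead position) | O=C1CC(C)(C)[C@H]2C[C@]1(C/C=C(\C)CCC=C(C)C)C(=O)[C@]1(CO[Si](c3ccccc3)(c3ccccc3)C(C)(C)C)CCC(C)(C)[C@H]1C2 | intermediate
31 | as 30 with free CH2OH on C3 (cis to C10) | O=C1CC(C)(C)[C@H]2C[C@]1(C/C=C(\C)CCC=C(C)C)C(=O)[C@]1(CO)CCC(C)(C)[C@H]1C2 | intermediate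
32 | as 30 with CHO (C2) on C3 (cis to C10) | O=C1CC(C)(C)[C@H]2C[C@]1(C/C=C(\C)CCC=C(C)C)C(=O)[C@]1(C=O)CCC(C)(C)[C@H]1C2 | intermediate
33 | caged aldol: target skeleton with C1–H and C2H(OH) (carbinol epimers), configuration at C1, C3, C5, C7, C11 as in 36 | CC(C)=CCC/C(C)=C/C[C@@]12C[C@H]3C[C@@H]4C(C)(C)CC[C@]4(C1=O)C(O)[C@@H](C2=O)C3(C)C | intermediate
34 | 1-debenzoyl target: caged 2,4,9-trione with C1–H, (1R,3R,5S,7R,11R) | CC(C)=CCC/C(C)=C/C[C@@]12C[C@H]3C[C@@H]4C(C)(C)CC[C@]4(C1=O)C(=O)[C@@H](C2=O)C3(C)C | intermediate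
35 | benzoyl chloride | O=C(Cl)c1ccccc1 | starting material
36 | CNP0168637.1, (1S,3S,5R,7R,11R) in the locants above | CC(C)=CCC/C(C)=C/C[C@@]12C[C@H]3C[C@@H]4C(C)(C)CC[C@]4(C1=O)C(=O)[C@@](C(=O)c1ccccc1)(C2=O)C3(C)C | target

**Step count and risks**
Total step count: 28 (27 in the main line plus step 4, which makes ketene acetal 8). Longest linear sequence: 27 steps (steps 1–3 and 5–28, from 1 to 36).

The three steps most likely to fail:

Step 23 (C- versus O-geranylation of the bridged β-diketone). The fallback sets out from 28 and comes back at 30. Instead of alkylating the sodium enolate with the bromide, 28 is treated with geranyl methyl carbonate and Pd(PPh3)4 (zerovalent palladium) in THF at rt. The methoxide released on ionisation deprotonates the diketone, and the soft enolate attacks the π-geranyl palladium complex at its unsubstituted terminus (Tsuji–Trost allylation). O-allylation is reversible under these conditions, so the C-geranyl product 30 accumulates; this fallback makes no new compound F0.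

Step 26 (enolisation of the neopentyl C1 methylene and aldol closure of ring A). The fallback sets out from 30 and comes back at 33. The only enolisable position of 30 is converted with LiN(SiMe3)2 and Me3SiCl into its silyl enol ether, which is brominated with N-bromosuccinimide at −78 °C to give the C1 α-bromo ketone F1. HF·pyridine removes the silyl ether to give the bromo alcohol F2, and Dess–Martin oxidation gives the bromo aldehyde F3. SmI2 in THF at −78 °C then reduces the C–Br bond to a samarium enolate at C1 under neutral conditions, and this closes onto the C2 aldehyde in a Reformatsky-type aldol reaction to give 33.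

Step 28 (direct C-benzoylation of the hindered bridgehead carbanion). The fallback sets out from 34 and comes back at 36. The lithiated bridgehead is trapped with I2 instead of the acid chloride, giving the bridgehead iodide F4. Iodine–magnesium exchange with i-PrMgCl·LiCl at −78 °C gives a less basic magnesium species that adds to benzaldehyde to give the carbinol F5 (either epimer). Dess–Martin oxidation of F5 gives 36.

**Further compounds**
F0 | step 23 | none | none
F1 | step 26 | C1-bromo derivative of 30 (α-bromo ketone, either C1 epimer) | O=C1C(Br)C(C)(C)[C@H]2C[C@]1(C/C=C(\C)CCC=C(C)C)C(=O)[C@]1(CO[Si](c3ccccc3)(c3ccccc3)C(C)(C)C)CCC(C)(C)[C@H]1C2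
F2 | step 26 | C1-bromo derivative of 31 (bromo alcohol) | O=C1C(Br)C(C)(C)[C@H]2C[C@]1(C/C=C(\C)CCC=C(C)C)C(=O)[C@]1(CO)CCC(C)(C)[C@H]1C2
F3 | step 26 | C1-bromo derivative of 32 (bromo aldehyde) | O=C1C(Br)C(C)(C)[C@H]2C[C@]1(C/C=C(\C)CCC=C(C)C)C(=O)[C@]1(C=O)CCC(C)(C)[C@H]1C2
F4 | step 28 | C1-iodo derivative of 34 (bridgehead iodide) | CC(C)=CCC/C(C)=C/C[C@@]12C[C@H]3C[C@@H]4C(C)(C)CC[C@]4(C1=O)C(=O)[C@@](I)(C2=O)C3(C)C
F5 | step 28 | C1-[hydroxy(phenyl)methyl] derivative of 34 (carbinol epimers) | CC(C)=CCC/C(C)=C/C[C@@]12C[C@H]3C[C@@H]4C(C)(C)CC[C@]4(C1=O)C(=O)[C@@](C(O)c1ccccc1)(C2=O)C3(C)C
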